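Watch the ratio c(right-handed product)/c(left-handed product), not the yield, and pool it over a whole run.

| setting | north-west | south-west | north-east | spring | summer | autumn |
|---|---|---|---|---|---|---|
| left-handed substrate | 27 mM | 27 mM | 27 mM | 27 mM | 27 mM | 27 mM |
| right-handed substrate | 27 mM | 27 mM | 27 mM | 27 mM | 27 mM | 27 mM |
| reagent | 3.2 equiv | 3.9 equiv | 5.8 equiv | 2.50 equiv | 4.00 equiv | 6.00 equiv |
| free catalyst | 0.42 mol% | 0.42 mol% | 0.42 mol% | 0.42 mol% | 0.42 mol% | 0.42 mol% |
| precatalyst | 5 mol% | 5 mol% | 5 mol% | 5 mol% | 5 mol% | 5 mol% |
| remark | run made earlier | run made earlier | run made earlier |  |  |  |
| time |  |  |  | 25 h | 25 h | 25 h |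

- north-west (time / h: left-handed product / %, right-handed product / %, left-handed substrate / %): 2.00: 16.1, 9.4, 35.1; 4.00: 28.4, 13.0, 26.2; 8.00: 41.7, 15.7, 19.2; 12.0: 50.9, 22.2, 16.0; 25.0: 62.0, 28.8, 5.8
- south-west (time / h: left-handed product / %, right-handed product / %, left-handed substrate / %): 5.00: 37.0, 15.7, 21.6; 10.0: 52.4, 21.1, 14.0; 15.0: 57.2, 25.2, 6.5; 20.0: 61.9, 27.0, 5.9; 25.0: 64.1, 28.6, 3.7
- north-east (time / h: left-handed product / %, right-handed product / %, left-handed substrate / %): 2.00: 29.7, 14.7, 26.5; 6.00: 48.9, 24.0, 11.7; 12.0: 61.9, 30.4, 4.4; 20.0: 67.3, 32.2, 2.3; 25.0: 64.4, 32.2, 0

(each reading ± 1 percentage point)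

- free catalyst is single-handed; left-handed substrate and right-handed substrate are mirror images of each other, charged as a racemate, each of them at the stated concentration
- "hardly changes" means that all values lie within two and a half points (for a concentration: within two and a half percent of the largest)

- share of left-handed product in all that became left-handed product or right-handed product for spring, summer, autumn, in this order
- how that number moves from the first to the last of them (falls all the way / falls, then rises / rises all the way / hardly changes / rises, then falls)

I began with the north-east run, where left-handed product read 67.3% at 20.0 h, above the 50.0% of the charge that was left-handed, so substrate was changing hands while it reacted, as in a dynamic kinetic resolution. But the ratio, the inverse of an apparent selectivity factor, stayed put in that run, reading 0.495 at 2.00 h and 0.500 at 25.0 h, so I froze it within each run and summed each product over the readings to thin the scatter. That gave 0.448 for the north-west run, 0.431 for the south-west run and 0.490 for the north-east run. The scatter did not separate the first two, so I averaged them to 0.439 at 3.55 equivalents, but the north-east value stood higher, and I kept that rise of the pooled ratio per equivalent of reagent as the reagent slope, 0.0227 per equivalent.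

Along that line I reckoned shares of 70.6% for spring, 69.0% for summer and 66.9% for autumn, a steady fall, with spring the least safe because its reagent lies below that of any run. The forecast gave 70.8%, 69.1% and 66.9%, falls all the way, close to my figures though not the same, on the ground that “Faster consumption therefore lets the fast enantiomer deplete more”.

The flask gave 70.8%, 69.5% and 67.4%, falls all the way.

    left-handed substrate + racemization catalyst ⇌ right-handed substrate + racemization catalyst, rate k1*[racemization catalyst]*[left-handed substrate] forward; the back reaction follows from the equilibrium constant (k = 1100 /M/h)
    reagent + free catalyst + right-handed substrate → free catalyst + right-handed product (k = 8700 /M²/h)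
    precatalyst → racemization catalyst (k = 0.0630 /h)
    free catalyst → spent catalyst (k = 0.0100 /h)
    reagent + free catalyst + left-handed substrate → free catalyst + left-handed product (k = 23000 /M²/h)

At 25.0 h the spring flask still held 11.1% of left-handed substrate and 11.2% of right-handed substrate, in percent of the two charged together. Spring's share means a ratio of 0.412, and adding the reagent slope of 0.0227 per equivalent over the 3.50 equivalents up to autumn gave 0.492, which is an autumn share of 67.0% against the 67.4% the autumn flask gave.

All runs were computed with made-up constants; noise was put on by code.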